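**Retrosynthetic overview**
1. Target 45 comes from desilylation of 44. The 28-membered ring (the only ring) is closed second to last by a macrocyclic Passerini reaction of isocyano acid 42 with butanal: the isocyanide carbon acts as a carbamoyl-anion equivalent and forms the Cα–C(=O) bond, the ester and the amide together.
2. 42 comes from a C15–C16 Suzuki coupling of alkenylboronate 19 (C1–C15) with Z-vinyl iodide 38 (C16–C24).
3. 19 comes from an alkyl–alkyl Negishi coupling (C5–C6) of bromo ester 4 (desymmetrised meso anhydride, C2/C4) with chloride 14 (C9 from a kinetically resolved epoxide, C13 from copper-catalysed asymmetric allylic alkylation).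
4. 38 comes from Duboudin carbomagnesiation of propargyl alcohol (sets the C16=C17 geometry) with the Grignard reagent of bromide 29; C23 is from ethyl (S)-4-chloro-3-hydroxybutanoate, C20/C21 from a Brown anti-diol allylboration.

Assumption: the identifier means exactly the stereoisomer drawn in the SMILES; each chiral catalyst or reagent is named as the antipode expected from its published selectivity model, from memory and not checked against the literature, and is exchanged for its mirror image if the first run shows the opposite sense.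

Carbon numbers C1–C24 follow the long chain from the lactone carbonyl (C1) to the CH2N carbon (C24).

**Route**

Step 1
Reactants: 1 cis-3,5-dimethyloxane-2,6-dione (meso-2,4-dimethylglutaric anhydride)
Product: 2 (2R,4S)-5-methoxy-2,4-dimethyl-5-oxopentanoic acid
Conditions: MeOH (10 equiv), (DHQD)2AQN [hydroquinidine anthraquinone-1,4-diyl diether] (10 mol%), Et2O, −40 °C
Reagents that add atoms: methanol (CO)
Why: Cinchona-alkaloid-catalysed desymmetrising methanolysis of the meso anhydride opens one enantiotopic carbonyl and so fixes both methyl-bearing centres (future C2 and C4, syn) in one operation.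

Step 2
Reactants: 2 (2R,4S)-5-methoxy-2,4-dimethyl-5-oxopentanoic acid
Product: 3 methyl (2S,4R)-5-hydroxy-2,4-dimethylpentanoate
Conditions: BH3·SMe2, THF, 0 °C → rt; H2O
Reagents that add atoms: none
Why: Chemoselective borane reduction takes the free carboxylic acid to the primary alcohol and leaves the methyl ester and both stereocentres untouched.

Step 3
Reactants: 3 methyl (2S,4R)-5-hydroxy-2,4-dimethylpentanoate
Product: 4 methyl (2S,4R)-5-bromo-2,4-dimethylpentanoate
Conditions: CBr4, PPh3, CH2Cl2, 0 °C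
Reagents that add atoms: carbon tetrabromide (BrC(Br)(Br)Br)
Why: Appel bromination converts the primary alcohol under neutral conditions before the hydroxy ester can lactonise.

Step 4
Reactants: 5 5-chloropent-1-ene
Product: 6 rac-2-(3-chloropropyl)oxirane
Conditions: mCPBA, CH2Cl2, 0 °C → rt
Reagents that add atoms: 3-chloroperbenzoic acid (OOC(=O)c1cccc(Cl)c1)
Why: Prilezhaev epoxidation of the terminal alkene; the primary chloride is inert.

Step 5
Reactants: 6 rac-2-(3-chloropropyl)oxirane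
Product: 7 (S)-2-(3-chloropropyl)oxirane
Conditions: (S,S)-(salen)Co(OAc) [salen = N,N′-bis(3,5-di-tert-butylsalicylidene)-1,2-cyclohexanediamine dianion] (0.5 mol%), H2O (0.55 equiv), 0 °C → rt, then distil
Reagents that add atoms: none
Why: Jacobsen hydrolytic kinetic resolution hydrolyses the (R)-epoxide and leaves the (S)-epoxide, which carries the future C9 centre, in high ee (maximum 50% yield).

Step 6
Reactants: 7 (S)-2-(3-chloropropyl)oxirane; 8 but-3-en-1-ylmagnesium bromide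
Product: 9 (R)-9-chloronon-1-en-6-ol
Conditions: 8 (1.3 equiv), CuI (10 mol%), THF, −40 → −20 °C; aq NH4Cl at −20 °C
Reagents that add atoms: none
Why: Copper-catalysed Grignard opening of the terminal epoxide at its CH2 end (SN2) keeps the carbinol configuration (now formally R); the cold quench stops the chloro alkoxide closing to a tetrahydrofuran.

Step 7
Reactants: 9 (R)-9-chloronon-1-en-6-ol
Product: 10 (R)-tert-butyl[(9-chloronon-1-en-6-yl)oxy]dimethylsilane
Conditions: TBSCl, imidazole, DMF, rt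
Reagents that add atoms: tert-butyldimethylsilyl chloride (CC(C)(C)[Si](C)(C)Cl)
Why: Standard silylation protects the C9 hydroxyl for the organometallic steps and the later formamide dehydration.

Step 8
Reactants: 10 (R)-tert-butyl[(9-chloronon-1-en-6-yl)oxy]dimethylsilane; 11 (E)-1,4-dibromobut-2-ene
Product: 12 (R,E)-tert-butyl[(1-bromo-10-chlorodec-2-en-7-yl)oxy]dimethylsilane
Conditions: 11 (4 equiv), second-generation Grubbs catalyst (3 mol%), CH2Cl2, 40 °C
Reagents that add atoms: none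
Why: Olefin cross-metathesis of the terminal alkene with excess symmetrical dibromide gives the (E)-allylic bromide; the alkyl chloride and silyl ether are spectators.

Step 9
Reactants: 12 (R,E)-tert-butyl[(1-bromo-10-chlorodec-2-en-7-yl)oxy]dimethylsilane; 13 ethylmagnesium bromide
Product: 14 tert-butyl{[(3S,7R)-10-chloro-3-ethyldec-1-en-7-yl]oxy}dimethylsilane
Conditions: 13 (1.3 equiv, slow addition), CuBr·SMe2 (3 mol%), (S,S)-Taniaphos (4 mol%), CH2Cl2, −78 °C
Reagents that add atoms: none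
Why: Feringa copper-catalysed asymmetric allylic alkylation delivers ethyl in an SN2′ sense to give the branched alkene and sets C13 (S) under ligand control.

Step 10
Reactants: 14 tert-butyl{[(3S,7R)-10-chloro-3-ethyldec-1-en-7-yl]oxy}dimethylsilane; 4 methyl (2S,4R)-5-bromo-2,4-dimethylpentanoate
Product: 17 methyl (2S,4S,9S,13S)-9-[(tert-butyldimethylsilyl)oxy]-13-ethyl-2,4-dimethylpentadec-14-enoate, via alkylmagnesium chloride 15 (not isolated), via alkylzinc chloride 16 (not isolated)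
Conditions: Mg, THF, 60 °C; ZnCl2, 0 °C; then 4 (0.9 equiv), [PdCl2(IPr)(3-chloropyridine)] (2 mol%), LiBr, THF/NMP, rt
Reagents that add atoms: none
Why: Alkyl–alkyl Negishi coupling (Organ conditions) joins C5 to C6; the zinc reagent does not touch the ester and no stereocentre is involved.

Step 11
Reactants: 17 methyl (2S,4S,9S,13S)-9-[(tert-butyldimethylsilyl)oxy]-13-ethyl-2,4-dimethylpentadec-14-enoate; 18 4,4,5,5-tetramethyl-2-vinyl-1,3,2-dioxaborolane
Product: 19 methyl (2S,4S,9S,13S,14E)-9-[(tert-butyldimethylsilyl)oxy]-13-ethyl-2,4-dimethyl-15-(4,4,5,5-tetramethyl-1,3,2-dioxaborolan-2-yl)pentadec-14-enoate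
Conditions: 18 (3 equiv), second-generation Hoveyda–Grubbs catalyst (5 mol%), CH2Cl2, 40 °C
Reagents that add atoms: none
Why: Cross-metathesis with the vinylboronate gives the E-alkenylboronate, the E preference being reinforced by the allylic branch.

Step 12
Reactants: 20 ethyl (S)-4-chloro-3-hydroxybutanoate
Product: 21 ethyl (S)-3-[(tert-butyldimethylsilyl)oxy]-4-chlorobutanoate
Conditions: TBSCl, imidazole, DMF, rt
Reagents that add atoms: tert-butyldimethylsilyl chloride (CC(C)(C)[Si](C)(C)Cl)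
Why: Standard silylation of the chiral-pool alcohol that becomes C23 (S).

Step 13
Reactants: 21 ethyl (S)-3-[(tert-butyldimethylsilyl)oxy]-4-chlorobutanoate
Product: 22 (S)-3-[(tert-butyldimethylsilyl)oxy]-4-chlorobutanal
Conditions: i-Bu2AlH (1.1 equiv), CH2Cl2, −78 °C; aq KNaC4H4O6
Reagents that add atoms: none
Why: Low-temperature half-reduction of the ester stops at the aldehyde because the tetrahedral aluminate survives until work-up.

Step 14
Reactants: 22 (S)-3-[(tert-butyldimethylsilyl)oxy]-4-chlorobutanal; 23 4,4,5,5-tetramethyl-2-(propa-1,2-dien-1-yl)-1,3,2-dioxaborolane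
Product: 26 (3R,4S,6S)-6-[(tert-butyldimethylsilyl)oxy]-7-chlorohept-1-ene-3,4-diol, via γ-borylallylborane 24 (not isolated), via borinate–boronate adduct 25 (not isolated)
Conditions: (+)-Ipc2BH, THF, 0 °C; 22, −78 °C; then H2O2, NaHCO3, THF/H2O, 0 °C → rt
Reagents that add atoms: hydrogen peroxide (OO)
Why: Brown (E)-γ-borylallylboration adds through a chair transition state on the re face under reagent control, and oxidation of the C–B bond with retention gives the anti diol, setting C21 (S) and C20 (R).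

Step 15
Reactants: 26 (3R,4S,6S)-6-[(tert-butyldimethylsilyl)oxy]-7-chlorohept-1-ene-3,4-diol
Product: 27 (3R,4S,6S)-3,4,6-tris[(tert-butyldimethylsilyl)oxy]-7-chlorohept-1-ene
Conditions: TBSOTf, 2,6-lutidine, CH2Cl2, −78 → 0 °C
Reagents that add atoms: tert-butyldimethylsilyl trifluoromethanesulfonate (CC(C)(C)[Si](C)(C)OS(=O)(=O)C(F)(F)F)
Why: Silyl triflate silylates both hindered secondary alcohols so that one fluoride step removes every protecting group at the end.

Step 16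
Reactants: 27 (3R,4S,6S)-3,4,6-tris[(tert-butyldimethylsilyl)oxy]-7-chlorohept-1-ene
Product: 29 (3R,4S,6S)-1-bromo-3,4,6-tris[(tert-butyldimethylsilyl)oxy]-7-chloroheptane, via alkylzirconocene chloride 28 (not isolated)
Conditions: Cp2Zr(H)Cl, CH2Cl2, rt; NBS, 0 °C
Reagents that add atoms: N-bromosuccinimide (O=C1CCC(=O)N1Br)
Why: Schwartz hydrozirconation puts zirconium on the terminal carbon and electrophilic bromination of the C–Zr bond gives the primary bromide (Hart–Schwartz halogenation).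

Step 17
Reactants: 29 (3R,4S,6S)-1-bromo-3,4,6-tris[(tert-butyldimethylsilyl)oxy]-7-chloroheptane; 30 prop-2-yn-1-ol
Product: 34 (2Z,5R,6S,8S)-5,6,8-tris[(tert-butyldimethylsilyl)oxy]-9-chloro-2-(iodomethylidene)nonan-1-ol, via bromomagnesium propargyl alkoxide 31 (not isolated), via alkylmagnesium bromide 32 (not isolated), via vinylmagnesium adduct 33 (not isolated)
Conditions: 30 (1.5 equiv), EtMgBr (1.5 equiv), Et2O, 0 °C; 29, Mg, Et2O, 35 °C; mix, CuI (15 mol%), −20 °C → rt; then I2, −78 → 0 °C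
Reagents that add atoms: iodine (II)
Why: Duboudin copper-catalysed anti-carbomagnesiation of the propargyl alkoxide puts the alkyl group on C17 and a chelated vinylmagnesium on C16 cis to CH2O, and iodinolysis with retention fixes the C16=C17 geometry.

Step 18
Reactants: 34 (2Z,5R,6S,8S)-5,6,8-tris[(tert-butyldimethylsilyl)oxy]-9-chloro-2-(iodomethylidene)nonan-1-ol
Product: 35 (1Z,5R,6S,8S)-5,6,8-tris[(tert-butyldimethylsilyl)oxy]-9-chloro-1-iodo-2-(methoxymethyl)non-1-ene
Conditions: NaH, MeI, THF, 0 °C → rt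
Reagents that add atoms: iodomethane (CI)
Why: Williamson etherification of the allylic alcohol; the fully substituted C17 leaves no hydrogen for elimination of the vinyl iodide.

Step 19
Reactants: 35 (1Z,5R,6S,8S)-5,6,8-tris[(tert-butyldimethylsilyl)oxy]-9-chloro-1-iodo-2-(methoxymethyl)non-1-ene
Product: 36 (1Z,5R,6S,8S)-9-azido-5,6,8-tris[(tert-butyldimethylsilyl)oxy]-1-iodo-2-(methoxymethyl)non-1-ene
Conditions: NaN3, NaI (cat.), DMF, 80 °C
Reagents that add atoms: sodium azide ([Na+].[N-]=[N+]=[N-])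
Why: SN2 displacement of the primary chloride by azide (iodide-assisted) introduces the C24 nitrogen without touching C23.

Step 20
Reactants: 36 (1Z,5R,6S,8S)-9-azido-5,6,8-tris[(tert-butyldimethylsilyl)oxy]-1-iodo-2-(methoxymethyl)non-1-ene
Product: 38 N-[(2S,4S,5R,8Z)-2,4,5-tris[(tert-butyldimethylsilyl)oxy]-9-iodo-8-(methoxymethyl)non-8-en-1-yl]formamide, via primary amine 37 (not isolated)
Conditions: PPh3, THF/H2O, 50 °C; then HCO2Et, 55 °C
Reagents that add atoms: ethyl formate (CCOC=O)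
Why: Staudinger reduction gives the amine, which is N-formylated by aminolysis of ethyl formate in the same flask.

Step 21
Reactants: 19 methyl (2S,4S,9S,13S,14E)-9-[(tert-butyldimethylsilyl)oxy]-13-ethyl-2,4-dimethyl-15-(4,4,5,5-tetramethyl-1,3,2-dioxaborolan-2-yl)pentadec-14-enoate; 38 N-[(2S,4S,5R,8Z)-2,4,5-tris[(tert-butyldimethylsilyl)oxy]-9-iodo-8-(methoxymethyl)non-8-en-1-yl]formamide
Product: 39 methyl (2S,4S,9S,13S,14E,16Z,20R,21S,23S)-9,20,21,23-tetrakis[(tert-butyldimethylsilyl)oxy]-13-ethyl-24-formamido-17-(methoxymethyl)-2,4-dimethyltetracosa-14,16-dienoate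
Conditions: Pd(dppf)Cl2 (5 mol%), AsPh3 (10 mol%), Cs2CO3, DMF/THF/H2O, rt
Reagents that add atoms: none
Why: Suzuki–Miyaura alkenyl–alkenyl coupling forms C15–C16 with retention of both olefin geometries, giving the (14E,16Z)-diene.

Step 22
Reactants: 39 methyl (2S,4S,9S,13S,14E,16Z,20R,21S,23S)-9,20,21,23-tetrakis[(tert-butyldimethylsilyl)oxy]-13-ethyl-24-formamido-17-(methoxymethyl)-2,4-dimethyltetracosa-14,16-dienoate
Product: 40 methyl (2S,4S,9S,13S,14E,16Z,20R,21S,23S)-9,20,21,23-tetrakis[(tert-butyldimethylsilyl)oxy]-13-ethyl-24-isocyano-17-(methoxymethyl)-2,4-dimethyltetracosa-14,16-dienoate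
Conditions: Burgess reagent (2 equiv), CH2Cl2, rt
Reagents that add atoms: none
Why: Burgess dehydration of the formamide gives the isocyanide under neutral conditions that spare the silyl ethers, diene and ester.

Step 23
Reactants: 40 methyl (2S,4S,9S,13S,14E,16Z,20R,21S,23S)-9,20,21,23-tetrakis[(tert-butyldimethylsilyl)oxy]-13-ethyl-24-isocyano-17-(methoxymethyl)-2,4-dimethyltetracosa-14,16-dienoate
Product: 42 (2S,4S,9S,13S,14E,16Z,20R,21S,23S)-9,20,21,23-tetrakis[(tert-butyldimethylsilyl)oxy]-13-ethyl-24-isocyano-17-(methoxymethyl)-2,4-dimethyltetracosa-14,16-dienoic acid, via lithium carboxylate 41 (not isolated)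
Conditions: LiOH·H2O, THF/MeOH/H2O, 35 °C; then aq NaH2PO4 (pH 5), 0 °C, extract into CHCl3 and use at once
Reagents that add atoms: lithium hydroxide ([Li+].[OH-])
Why: Saponification of the methyl ester (the isocyanide is base-stable) followed by a cold pH 5 buffer frees the acid without hydrolysing the isocyanide or epimerising C2.

Step 24
Reactants: 42 (2S,4S,9S,13S,14E,16Z,20R,21S,23S)-9,20,21,23-tetrakis[(tert-butyldimethylsilyl)oxy]-13-ethyl-24-isocyano-17-(methoxymethyl)-2,4-dimethyltetracosa-14,16-dienoic acid; 43 butanal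
Product: 44 (2S,6S,8S,9R,12Z,14E,16S,20S,25S,27S)-6,8,9,20-tetrakis[(tert-butyldimethylsilyl)oxy]-16-ethyl-12-(methoxymethyl)-25,27-dimethyl-2-propyl-1-oxa-4-azacyclooctacosa-12,14-diene-3,28-dione
Conditions: 43 (5 equiv), (R)-TRIP [(R)-3,3′-bis(2,4,6-triisopropylphenyl)-1,1′-binaphthyl-2,2′-diyl hydrogen phosphate] (20 mol%), CHCl3, rt, 42 added over 24 h (final 1 mM), then 24 h
Reagents that add atoms: none
Why: Proposed new method: an intramolecular chiral-phosphoric-acid-catalysed Passerini reaction in which the phosphoric acid binds the acid–aldehyde pair, the isocyanide carbon (a carbamoyl-anion equivalent) attacks the aldehyde carbon on the face the catalyst leaves open to give the (S) centre, the nitrilium is trapped by the tethered carboxylate and Mumm acyl transfer closes the 28-membered ring while forming the ester and the amide; the closest known reactions are the chiral-phosphoric-acid-catalysed three-component Passerini reaction and Passerini macrocyclisations of α-isocyano-ω-carboxylic acids.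

Step 25
Reactants: 44 (2S,6S,8S,9R,12Z,14E,16S,20S,25S,27S)-6,8,9,20-tetrakis[(tert-butyldimethylsilyl)oxy]-16-ethyl-12-(methoxymethyl)-25,27-dimethyl-2-propyl-1-oxa-4-azacyclooctacosa-12,14-diene-3,28-dione
Product: 45 (2S,6S,8S,9R,12Z,14E,16S,20S,25S,27S)-16-ethyl-6,8,9,20-tetrahydroxy-12-(methoxymethyl)-25,27-dimethyl-2-propyl-1-oxa-4-azacyclooctacosa-12,14-diene-3,28-dione
Conditions: HF·pyridine, pyridine, THF, 0 °C → rt; final HPLC
Reagents that add atoms: none
Why: Fluoride-mediated global desilylation under buffered, mildly acidic conditions removes all four silyl ethers without opening or transposing the α-acyloxy amide ester.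

**Compound list**
1 | cis-3,5-dimethyloxane-2,6-dione (meso-2,4-dimethylglutaric anhydride) | O=C1[C@@H](C)C[C@@H](C)C(=O)O1 | starting material
2 | (2R,4S)-5-methoxy-2,4-dimethyl-5-oxopentanoic acid | COC(=O)[C@@H](C)C[C@@H](C)C(=O)O | intermediate
3 | methyl (2S,4R)-5-hydroxy-2,4-dimethylpentanoate | COC(=O)[C@@H](C)C[C@@H](C)CO | intermediate
4 | methyl (2S,4R)-5-bromo-2,4-dimethylpentanoate | COC(=O)[C@@H](C)C[C@@H](C)CBr | intermediate
5 | 5-chloropent-1-ene | C=CCCCCl | starting material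
6 | rac-2-(3-chloropropyl)oxirane | ClCCCC1CO1 | intermediate
7 | (S)-2-(3-chloropropyl)oxirane | ClCCC[C@H]1CO1 | intermediate
8 | but-3-en-1-ylmagnesium bromide | C=CCC[Mg]Br | starting material
9 | (R)-9-chloronon-1-en-6-ol | ClCCC[C@H](O)CCCC=C | intermediate
10 | (R)-tert-butyl[(9-chloronon-1-en-6-yl)oxy]dimethylsilane | ClCCC[C@H](O[Si](C)(C)C(C)(C)C)CCCC=C | intermediate
11 | (E)-1,4-dibromobut-2-ene | BrC/C=C/CBr | starting material
12 | (R,E)-tert-butyl[(1-bromo-10-chlorodec-2-en-7-yl)oxy]dimethylsilane | ClCCC[C@H](O[Si](C)(C)C(C)(C)C)CCC/C=C/CBr | intermediate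
13 | ethylmagnesium bromide | CC[Mg]Br | starting material
14 | tert-butyl{[(3S,7R)-10-chloro-3-ethyldec-1-en-7-yl]oxy}dimethylsilane | ClCCC[C@H](O[Si](C)(C)C(C)(C)C)CCC[C@H](CC)C=C | intermediate
15 | {(4R,8S)-4-[(tert-butyldimethylsilyl)oxy]-8-ethyldec-9-en-1-yl}magnesium chloride | Cl[Mg]CCC[C@H](O[Si](C)(C)C(C)(C)C)CCC[C@H](CC)C=C | intermediate
16 | {(4R,8S)-4-[(tert-butyldimethylsilyl)oxy]-8-ethyldec-9-en-1-yl}zinc chloride | Cl[Zn]CCC[C@H](O[Si](C)(C)C(C)(C)C)CCC[C@H](CC)C=C | intermediate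
17 | methyl (2S,4S,9S,13S)-9-[(tert-butyldimethylsilyl)oxy]-13-ethyl-2,4-dimethylpentadec-14-enoate | COC(=O)[C@@H](C)C[C@@H](C)CCCC[C@H](O[Si](C)(C)C(C)(C)C)CCC[C@H](CC)C=C | intermediate
18 | 4,4,5,5-tetramethyl-2-vinyl-1,3,2-dioxaborolane | C=CB1OC(C)(C)C(C)(C)O1 | starting material
19 | methyl (2S,4S,9S,13S,14E)-9-[(tert-butyldimethylsilyl)oxy]-13-ethyl-2,4-dimethyl-15-(4,4,5,5-tetramethyl-1,3,2-dioxaborolan-2-yl)pentadec-14-enoate | COC(=O)[C@@H](C)C[C@@H](C)CCCC[C@H](O[Si](C)(C)C(C)(C)C)CCC[C@H](CC)/C=C/B1OC(C)(C)C(C)(C)O1 | intermediate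
20 | ethyl (S)-4-chloro-3-hydroxybutanoate | CCOC(=O)C[C@H](O)CCl | starting material
21 | ethyl (S)-3-[(tert-butyldimethylsilyl)oxy]-4-chlorobutanoate | CCOC(=O)C[C@H](O[Si](C)(C)C(C)(C)C)CCl | intermediate
22 | (S)-3-[(tert-butyldimethylsilyl)oxy]-4-chlorobutanal | O=CC[C@H](O[Si](C)(C)C(C)(C)C)CCl | intermediate
23 | 4,4,5,5-tetramethyl-2-(propa-1,2-dien-1-yl)-1,3,2-dioxaborolane (allenylboronic acid pinacol ester) | C=C=CB1OC(C)(C)C(C)(C)O1 | starting material
24 | (E)-{3-[bis(isopinocampheyl)boryl]prop-1-en-1-yl}boronic acid pinacol ester, from (+)-Ipc2BH | C[C@@H]1[C@H](C[C@H]2C[C@@H]1C2(C)C)B(C/C=C/B1OC(C)(C)C(C)(C)O1)[C@H]1C[C@H]2C[C@@H]([C@@H]1C)C2(C)C | intermediate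
25 | allylboration adduct: the 3,4-anti hept-1-ene of 26 carrying the pinacol boronate on C3 and the bis(isopinocampheyl)borinate on the C4 oxygen | C=C[C@@H](B1OC(C)(C)C(C)(C)O1)[C@@H](OB([C@H]1C[C@H]2C[C@@H]([C@@H]1C)C2(C)C)[C@H]1C[C@H]2C[C@@H]([C@@H]1C)C2(C)C)C[C@H](O[Si](C)(C)C(C)(C)C)CCl | intermediate
26 | (3R,4S,6S)-6-[(tert-butyldimethylsilyl)oxy]-7-chlorohept-1-ene-3,4-diol | C=C[C@@H](O)[C@@H](O)C[C@H](O[Si](C)(C)C(C)(C)C)CCl | intermediate
27 | (3R,4S,6S)-3,4,6-tris[(tert-butyldimethylsilyl)oxy]-7-chlorohept-1-ene | C=C[C@@H](O[Si](C)(C)C(C)(C)C)[C@@H](O[Si](C)(C)C(C)(C)C)C[C@H](O[Si](C)(C)C(C)(C)C)CCl | intermediate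
28 | [(3R,4S,6S)-3,4,6-tris[(tert-butyldimethylsilyl)oxy]-7-chloroheptyl]bis(cyclopentadienyl)zirconium chloride | Cl[Zr](C1C=CC=C1)(C1C=CC=C1)CC[C@@H](O[Si](C)(C)C(C)(C)C)[C@@H](O[Si](C)(C)C(C)(C)C)C[C@H](O[Si](C)(C)C(C)(C)C)CCl | intermediate
29 | (3R,4S,6S)-1-bromo-3,4,6-tris[(tert-butyldimethylsilyl)oxy]-7-chloroheptane | BrCC[C@@H](O[Si](C)(C)C(C)(C)C)[C@@H](O[Si](C)(C)C(C)(C)C)C[C@H](O[Si](C)(C)C(C)(C)C)CCl | intermediate
30 | prop-2-yn-1-ol | C#CCO | starting material
31 | bromomagnesium prop-2-yn-1-olate | C#CCO[Mg]Br | intermediate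
32 | [(3R,4S,6S)-3,4,6-tris[(tert-butyldimethylsilyl)oxy]-7-chloroheptyl]magnesium bromide | Br[Mg]CC[C@@H](O[Si](C)(C)C(C)(C)C)[C@@H](O[Si](C)(C)C(C)(C)C)C[C@H](O[Si](C)(C)C(C)(C)C)CCl | intermediate
33 | (Z)-vinylmagnesium bromide/bromomagnesium alkoxide adduct (Mg on C16 cis to CH2O) | Br[Mg]/C=C(\CO[Mg]Br)CC[C@@H](O[Si](C)(C)C(C)(C)C)[C@@H](O[Si](C)(C)C(C)(C)C)C[C@H](O[Si](C)(C)C(C)(C)C)CCl | intermediate
34 | (2Z,5R,6S,8S)-5,6,8-tris[(tert-butyldimethylsilyl)oxy]-9-chloro-2-(iodomethylidene)nonan-1-ol | I/C=C(\CO)CC[C@@H](O[Si](C)(C)C(C)(C)C)[C@@H](O[Si](C)(C)C(C)(C)C)C[C@H](O[Si](C)(C)C(C)(C)C)CCl | intermediate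
35 | (1Z,5R,6S,8S)-5,6,8-tris[(tert-butyldimethylsilyl)oxy]-9-chloro-1-iodo-2-(methoxymethyl)non-1-ene | I/C=C(\COC)CC[C@@H](O[Si](C)(C)C(C)(C)C)[C@@H](O[Si](C)(C)C(C)(C)C)C[C@H](O[Si](C)(C)C(C)(C)C)CCl | intermediate
36 | (1Z,5R,6S,8S)-9-azido-5,6,8-tris[(tert-butyldimethylsilyl)oxy]-1-iodo-2-(methoxymethyl)non-1-ene | I/C=C(\COC)CC[C@@H](O[Si](C)(C)C(C)(C)C)[C@@H](O[Si](C)(C)C(C)(C)C)C[C@H](O[Si](C)(C)C(C)(C)C)CN=[N+]=[N-] | intermediate
37 | (2S,4S,5R,8Z)-2,4,5-tris[(tert-butyldimethylsilyl)oxy]-9-iodo-8-(methoxymethyl)non-8-en-1-amine | I/C=C(\COC)CC[C@@H](O[Si](C)(C)C(C)(C)C)[C@@H](O[Si](C)(C)C(C)(C)C)C[C@H](O[Si](C)(C)C(C)(C)C)CN | intermediate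
38 | N-[(2S,4S,5R,8Z)-2,4,5-tris[(tert-butyldimethylsilyl)oxy]-9-iodo-8-(methoxymethyl)non-8-en-1-yl]formamide | I/C=C(\COC)CC[C@@H](O[Si](C)(C)C(C)(C)C)[C@@H](O[Si](C)(C)C(C)(C)C)C[C@H](O[Si](C)(C)C(C)(C)C)CNC=O | intermediate
39 | methyl (2S,4S,9S,13S,14E,16Z,20R,21S,23S)-9,20,21,23-tetrakis[(tert-butyldimethylsilyl)oxy]-13-ethyl-24-formamido-17-(methoxymethyl)-2,4-dimethyltetracosa-14,16-dienoate | COC(=O)[C@@H](C)C[C@@H](C)CCCC[C@H](O[Si](C)(C)C(C)(C)C)CCC[C@H](CC)/C=C/C=C(\COC)CC[C@@H](O[Si](C)(C)C(C)(C)C)[C@@H](O[Si](C)(C)C(C)(C)C)C[C@H](O[Si](C)(C)C(C)(C)C)CNC=O | intermediate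
40 | methyl (2S,4S,9S,13S,14E,16Z,20R,21S,23S)-9,20,21,23-tetrakis[(tert-butyldimethylsilyl)oxy]-13-ethyl-24-isocyano-17-(methoxymethyl)-2,4-dimethyltetracosa-14,16-dienoate | COC(=O)[C@@H](C)C[C@@H](C)CCCC[C@H](O[Si](C)(C)C(C)(C)C)CCC[C@H](CC)/C=C/C=C(\COC)CC[C@@H](O[Si](C)(C)C(C)(C)C)[C@@H](O[Si](C)(C)C(C)(C)C)C[C@H](O[Si](C)(C)C(C)(C)C)C[N+]#[C-] | intermediate
41 | lithium salt of acid 42 | [Li+].[O-]C(=O)[C@@H](C)C[C@@H](C)CCCC[C@H](O[Si](C)(C)C(C)(C)C)CCC[C@H](CC)/C=C/C=C(\COC)CC[C@@H](O[Si](C)(C)C(C)(C)C)[C@@H](O[Si](C)(C)C(C)(C)C)C[C@H](O[Si](C)(C)C(C)(C)C)C[N+]#[C-] | intermediate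
42 | (2S,4S,9S,13S,14E,16Z,20R,21S,23S)-9,20,21,23-tetrakis[(tert-butyldimethylsilyl)oxy]-13-ethyl-24-isocyano-17-(methoxymethyl)-2,4-dimethyltetracosa-14,16-dienoic acid | OC(=O)[C@@H](C)C[C@@H](C)CCCC[C@H](O[Si](C)(C)C(C)(C)C)CCC[C@H](CC)/C=C/C=C(\COC)CC[C@@H](O[Si](C)(C)C(C)(C)C)[C@@H](O[Si](C)(C)C(C)(C)C)C[C@H](O[Si](C)(C)C(C)(C)C)C[N+]#[C-] | intermediate
43 | butanal | CCCC=O | starting material
44 | (2S,6S,8S,9R,12Z,14E,16S,20S,25S,27S)-6,8,9,20-tetrakis[(tert-butyldimethylsilyl)oxy]-16-ethyl-12-(methoxymethyl)-25,27-dimethyl-2-propyl-1-oxa-4-azacyclooctacosa-12,14-diene-3,28-dione | CCC[C@@H]1OC(=O)[C@@H](C)C[C@@H](C)CCCC[C@H](O[Si](C)(C)C(C)(C)C)CCC[C@H](CC)/C=C/C=C(\COC)CC[C@@H](O[Si](C)(C)C(C)(C)C)[C@@H](O[Si](C)(C)C(C)(C)C)C[C@H](O[Si](C)(C)C(C)(C)C)CNC1=O | intermediate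
45 | (2S,6S,8S,9R,12Z,14E,16S,20S,25S,27S)-16-ethyl-6,8,9,20-tetrahydroxy-12-(methoxymethyl)-25,27-dimethyl-2-propyl-1-oxa-4-azacyclooctacosa-12,14-diene-3,28-dione (CNP0221503.1) | CCC[C@@H]1OC(=O)[C@@H](C)C[C@@H](C)CCCC[C@H](O)CCC[C@H](CC)/C=C/C=C(\COC)CC[C@@H](O)[C@@H](O)C[C@H](O)CNC1=O | target

**Totals**
Total step count: 25.
Longest linear sequence: 14 steps (20 → 45, steps 12–25); the other branches are 13 steps (5 → 45) and 10 steps (1 → 45).

**Three steps most likely to fail, each with a fallback**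

Step 24 (macrocyclic Passerini reaction). Ring closure, the key C–C bond and the last stereocentre all depend on one untested step; oligomerisation or poor facial control are the likely failures. The fallback sets out from 19 and 38 and comes back at 44. It makes the same bond intermolecularly, where the three-component reaction is well behaved, and closes the ring at the diene instead. Compound 38 is dehydrated with Burgess reagent to the vinyl iodide isocyanide F1. The ester of 19 is cleaved with Me3SnOH (1,2-dichloroethane, 70 °C) to the alkenylboronate acid F2. F1, F2 and butanal 43 are combined at 0.5 M in CHCl3 with (R)-TRIP to give the linear α-acyloxy amide F3, whose diastereomers can be separated at this stage. A macrocyclic Suzuki coupling of F3 (Pd(dppf)Cl2, AsPh3, Cs2CO3, DMF/THF/H2O, 2 mM) then gives 44.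

Step 17 (Duboudin carbomagnesiation with a precious Grignard reagent). The Grignard reagent is used near 1:1 and can be lost to deprotonation of the alkyne or to sluggish addition. The fallback sets out from 29 and comes back at 35. It builds the trisubstituted alkene by syn addition to an alkyne rather than anti carbomagnesiation. Bromide 29 is alkylated with lithium acetylide–ethylenediamine in DMSO to the terminal alkyne F4. Silylformylation (Me2PhSiH, CO 20 bar, Rh4(CO)12, Et3N, toluene, 90 °C) puts the formyl group on the internal carbon and silicon cis to it on the terminal carbon, giving the silyl enal F5. NaBH4 gives the allylic alcohol F6, and NaH/MeI gives the methyl ether vinylsilane F7. Iododesilylation with NIS in (CF3)2CHOH, with retention, gives 35.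

Step 10 (alkyl–alkyl Negishi coupling). The bromide is β-branched, so slow oxidative addition and β-hydride elimination may erode the yield. The fallback sets out from 14 and 3 and comes back at 17. It replaces the palladium/zinc cross-coupling by a direct copper-mediated SN2 alkylation of a different electrophile. Alcohol 3 is converted (Tf2O, 2,6-lutidine, CH2Cl2, −78 °C) into the primary triflate F8. The Grignard reagent 15, made from 14 as in step 10, displaces the triflate under Li2CuCl4 catalysis (THF, −78 → −30 °C), a temperature at which the methyl ester is not attacked, to give 17.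

Further compounds
F1 | step 24 | (1Z,5R,6S,8S)-5,6,8-tris[(tert-butyldimethylsilyl)oxy]-1-iodo-9-isocyano-2-(methoxymethyl)non-1-ene | I/C=C(\COC)CC[C@@H](O[Si](C)(C)C(C)(C)C)[C@@H](O[Si](C)(C)C(C)(C)C)C[C@H](O[Si](C)(C)C(C)(C)C)C[N+]#[C-]
F2 | step 24 | (2S,4S,9S,13S,14E)-9-[(tert-butyldimethylsilyl)oxy]-13-ethyl-2,4-dimethyl-15-(4,4,5,5-tetramethyl-1,3,2-dioxaborolan-2-yl)pentadec-14-enoic acid | OC(=O)[C@@H](C)C[C@@H](C)CCCC[C@H](O[Si](C)(C)C(C)(C)C)CCC[C@H](CC)/C=C/B1OC(C)(C)C(C)(C)O1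
F3 | step 24 | (S)-1-oxo-1-{[(2S,4S,5R,8Z)-2,4,5-tris[(tert-butyldimethylsilyl)oxy]-9-iodo-8-(methoxymethyl)non-8-en-1-yl]amino}pentan-2-yl ester of acid F2 | I/C=C(\COC)CC[C@@H](O[Si](C)(C)C(C)(C)C)[C@@H](O[Si](C)(C)C(C)(C)C)C[C@H](O[Si](C)(C)C(C)(C)C)CNC(=O)[C@H](CCC)OC(=O)[C@@H](C)C[C@@H](C)CCCC[C@H](O[Si](C)(C)C(C)(C)C)CCC[C@H](CC)/C=C/B1OC(C)(C)C(C)(C)O1
F4 | step 17 | (5R,6S,8S)-5,6,8-tris[(tert-butyldimethylsilyl)oxy]-9-chloronon-1-yne | C#CCC[C@@H](O[Si](C)(C)C(C)(C)C)[C@@H](O[Si](C)(C)C(C)(C)C)C[C@H](O[Si](C)(C)C(C)(C)C)CCl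
F5 | step 17 | (2Z,5R,6S,8S)-5,6,8-tris[(tert-butyldimethylsilyl)oxy]-9-chloro-2-{[dimethyl(phenyl)silyl]methylidene}nonanal | O=C/C(=C\[Si](C)(C)c1ccccc1)CC[C@@H](O[Si](C)(C)C(C)(C)C)[C@@H](O[Si](C)(C)C(C)(C)C)C[C@H](O[Si](C)(C)C(C)(C)C)CCl
F6 | step 17 | (2Z,5R,6S,8S)-5,6,8-tris[(tert-butyldimethylsilyl)oxy]-9-chloro-2-{[dimethyl(phenyl)silyl]methylidene}nonan-1-ol | OC/C(=C\[Si](C)(C)c1ccccc1)CC[C@@H](O[Si](C)(C)C(C)(C)C)[C@@H](O[Si](C)(C)C(C)(C)C)C[C@H](O[Si](C)(C)C(C)(C)C)CCl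
F7 | step 17 | [(1Z,5R,6S,8S)-5,6,8-tris[(tert-butyldimethylsilyl)oxy]-9-chloro-2-(methoxymethyl)non-1-en-1-yl]dimethyl(phenyl)silane | COC/C(=C\[Si](C)(C)c1ccccc1)CC[C@@H](O[Si](C)(C)C(C)(C)C)[C@@H](O[Si](C)(C)C(C)(C)C)C[C@H](O[Si](C)(C)C(C)(C)C)CCl
F8 | step 10 | methyl (2S,4R)-2,4-dimethyl-5-{[(trifluoromethyl)sulfonyl]oxy}pentanoate | COC(=O)[C@@H](C)C[C@@H](C)COS(=O)(=O)C(F)(F)F
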